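## The problem

Compound 31 (CNP0141385.1) is a germacrane-type sesquiterpene lactone. Its ten-membered carbocycle C1–C10 is bridged by an oxygen between C3 and C10, so that C1 (ketone), C2=C3 (enol ether) and the quaternary C10 form a 3(2H)-furanone. C7 and C8 carry a trans-fused α-methylene-γ-butyrolactone (C11, C12, C13; ring oxygen on C8).

Five of the six stereocentres are contiguous (4S,5S,6S,7R,8S). The C4 methyl and C5 hydroxyl are syn, the C5 and C6 oxygens are syn, the C6 oxygen is anti to the C8 branch of C7 (the arrangement of a trans 6,12-lactone), and H7/H8 are trans. C4/C5 can be set by a reagent, C6 and C7 have to be relayed from C5, and C8 from C7. The sixth centre, the oxygenated quaternary C10 (R), is insulated from the others by the C9 methylene and the planar furanone, so it has to be bought.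

The methylene lactone is a Michael and radical acceptor and isomerises under base. The furanone is a vinylogous ester with an acidic C4–H. The C6 isobutyrate sits beside a free C5 hydroxyl and can migrate. A medium ring has to be closed against transannular strain.

The enabling feature is C9. It is the only unfunctionalised methylene of the carbocycle and lies between the quaternary C10 and C8, whose oxygen is γ to the carboxyl carbon C12. A C8=C9 double bond is therefore first a metathesis site between two vinyl groups and then the acceptor for a 5-exo halolactonisation that delivers the lactone oxygen to C8.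

## Retrosynthesis

**Lactone last (31 ⇒ 30 ⇒ 29 ⇒ 28).** The C5 silyl ether of 30 is the only protecting group left at the end. The C9–H bond of 30 is traced to the C9–I bond of iodolactone 29, and the O–C8 and C9–I bonds of 29 to the Z alkene and tert-butyl ester of cyclodecene 28. Cutting here rather than carrying a finished lactone through the synthesis removes C8 as a stereocentre of the open chain and keeps the acrylate unit as a robust tert-butyl ester. The forward step has to attack C8 from the carboxyl side only, anti to iodine, and C7 has to decide the C8 configuration.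

**Ring closure (28 ⇒ 27).** The C8=C9 bond is cut to two vinyl groups, one on C7 and one on the quaternary C10. A closure at C6–C7 would create two stereocentres in a macrocyclisation, and closures at C1–C2 or C3–C4 would build the furanone inside a strained ring. Here the furanone already ties C3 to C10 and no stereocentre is formed. Triene ester 27 is an open chain on a preformed heterocycle. The forward reaction has to distinguish two monosubstituted alkenes from the acrylate and enol ether double bonds and to beat oligomerisation.

**C6 ester and C6 configuration (27 ⇒ 26 ⇒ 25 ⇒ 24).** The isobutyrate of 27 comes from alcohol 26. Indium reagents from Z-configured 2-(bromomethyl)alk-2-enoates place hydroxyl and γ-substituent syn, and α-silyloxy aldehydes are attacked anti to the silyloxy group. The direct adduct 24 is therefore expected with the correct C7 but the epimeric C6. Intermolecular displacement at C6, flanked by two branched carbons, is not trusted. C6 is instead taken through ketone 25, where the C5 silyloxy group and the C7 substituents both direct hydride to the face that gives 26.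

**C6–C7 bond (24 ⇒ 18 + 22).** The bond between the aldehyde carbon of 18 and the vinyl-bearing carbon of dienyl bromide 22 is cut. One Barbier step then brings in C7 with both its vinyl group and the complete acrylate unit. Attaching these two groups one after the other would need several steps. The forward reaction must bond at the central carbon of the pentadienyl system and relay the C5 configuration to C7.

**Dienyl bromide (22 ⇒ 21 ⇒ 19 + 20).** Bromide 22 is the allylic transposition product of alcohol 21, which is the Morita–Baylis–Hillman adduct of tert-butyl acrylate 19 and acrolein 20.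

**C6 oxidation level (18 ⇒ 17 ⇒ 16).** Aldehyde 18 is unmasked from the 4-methoxybenzyl ether 16 by way of alcohol 17. C6 cannot be carried as a vinyl group, because it could not be cleaved selectively beside the C10 vinyl group.

**Furanone (16 ⇒ 14 ⇒ 13 ⇒ 11 + 4).** The O–C3 bond is cut by cyclodehydration of a hydroxy 1,3-diketone (from 14), and C1–C2 by an aldol between methyl ketone 11 and aldehyde 4. Esterifying a tertiary alcohol with an α-branched acid and then closing by an intramolecular Claisen condensation would be the alternative. The aldol route avoids that hindered ester and strong base on the epimerisable C4.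

**C4 and C5 (11 ⇒ 10 ⇒ 9 ⇒ 8 ⇒ 5 + 6).** An Evans syn aldol between imide 5 and aldehyde 6 sets both centres under reagent control. The Weinreb amide 9/10 then gives the methyl ketone without touching C4.

**C10 (4 ⇒ 3 ⇒ 2 ⇒ 1).** The quaternary centre is taken from (S)-2-methylglycidol 1. Its epoxide CH2 becomes the vinyl group by one-carbon homologation with a sulfonium ylide, and its CH2OH becomes C1.

## Roads not taken

**Alternative 1:** The cut is C3–C4, paid for by the C1–C6 bond of a six-membered ring derived from carvone. KH with 18-crown-6 would convert a tertiary 1-alkynyl-2-propenyl cyclohexanol into its alkoxide. The [3,3] shift then forms C3–C4, breaks C1–C6 and, after protonation of the allenolate, gives cyclodecadienone A1.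
- Merits: the ring expansion is unimolecular and needs neither dilution nor a catalyst. C7, C8 and C10 come from a cheap terpene, and the C8 oxygen is present with defined configuration, so no iodolactonisation or deiodination is needed. The E-C5=C6 alkene is the right precursor of a syn 5,6-diol.
- Weak points: C4 is set by the chair/boat preference of the sigmatropic step, not by a reagent. After the ring is made, almost everything is still missing: the oxygen bridge and re-oxidation to the furanone, face-selective dihydroxylation of a mobile medium ring, differentiation of O5 from O6, and oxidation of the side chain to the acrylate.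
- Comparison: this road is better in the ring-forming step and at C8. The chosen plan sets against it that C4–C7 and the furanone are complete and differentiated before closure, so only one C–O bond and one reduction follow.

**Alternative 2:** The cut is C9–C10 and O–C10, with a tetrahydropyran as template. Cu(CF3COCHCOCF3)2 (divalent copper) would decompose an α-methyl diazoketone. The pyran oxygen captures the carbenoid carbon, and a [2,3] shift of the C7 vinyl group forms C9–C10 and breaks O–C7, giving the oxygen-bridged Z-cyclodecenone A2.
- Merits: both rings and the quaternary C10 arise in one catalytic step at normal concentration. The Z alkene is formed selectively, and the C5 and C6 oxygens are already differentiated. In ring-forming efficiency this road is better than metathesis.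
- Weak points: A2 has neither C11–C13 nor the C8 oxygen. They would have to be added to C7=C8 in a medium ring (for example epoxidation and opening at C7 by a carbon nucleophile, lactonisation, late α-methylenation under base), and the oxolanone must still be dehydrogenated. C10 is created in the rearrangement instead of being bought.
- Comparison: the chosen plan sets against it that C7 enters the ring closure with the whole acrylate unit, so the most sensitive group never has to be made on the bicycle.

**Alternative 3:** The cut is C1–C2 together with the O–C3 bond of an isoxazoline. NaOCl would turn a C1 aldoxime into the nitrile oxide, which adds to the terminal C2=C3 vinyl group on C4 and closes the carbocycle as the 1,3-bridged isoxazoline A3.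
- Merits: the cycloadduct is a masked β-hydroxy ketone. N–O cleavage, oxidation and cyclodehydration with the C10 oxygen give the furanone, so ring closure and heterocycle share one functional group. The regiochemistry is the normal one for a terminal alkene. C8 and the lactone ring are fixed before cyclisation, so no iodine chemistry is needed. In these respects it is at least as good as the chosen plan.
- Weak points: the open-chain precursor must carry all six centres including the C7/C8 lactone, which lengthens the linear sequence. Nitrile oxide dimerisation competes at the required dilution. The exocyclic methylene must be added last by enolate chemistry, in the presence of a γ-acidic furanone and a migratory ester.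
- Comparison: the chosen plan sets against it a short assembly of C7 by one Barbier step and the absence of any late strong-base step.

Key step: step 19

Assumption: atoms carry germacrane numbers (C1–C10 ring, C11–C13 lactone carbons). Aldehyde 6 is taken as purchasable. Bromide 22 is assumed to behave in the indium reaction like simpler Z-configured 2-(bromomethyl)alk-2-enoates (bonding at the substituted terminus, hydroxyl and vinyl syn).

## Route

Step 1
Reactants: 1 (S)-2-methylglycidol
Product: 2 (R)-2-methylbut-3-ene-1,2-diol
Conditions: Me3S+ I−, n-BuLi, THF, −10 °C to rt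
Reagents that add atoms: trimethylsulfonium iodide, C[S+](C)C.[I-]
Why: Dimethylsulfonium methylide opens the epoxide at its CH2 and the resulting β-alkoxy sulfonium salt eliminates Me2S, so the epoxide carbon becomes a vinyl group (one-carbon homologation of an epoxide to an allylic alcohol). No bond to the quaternary carbon is broken, and the Payne rearrangement of this alkoxide is degenerate, so the configuration is kept.

Step 2
Reactants: 2 (R)-2-methylbut-3-ene-1,2-diol
Product: 3 (R)-2-methyl-1,2-bis(triethylsilyloxy)but-3-ene
Conditions: Et3SiOTf, 2,6-lutidine, CH2Cl2, −78 to 0 °C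
Reagents that add atoms: triethylsilyl trifluoromethanesulfonate, CC[Si](CC)(CC)OS(=O)(=O)C(F)(F)F
Why: The silyl triflate silylates the tertiary as well as the primary hydroxyl; the tertiary silyl ether later releases the furanone oxygen under mild acid.

Step 3
Reactants: 3 (R)-2-methyl-1,2-bis(triethylsilyloxy)but-3-ene
Product: 4 (R)-2-methyl-2-(triethylsilyloxy)but-3-enal
Conditions: (COCl)2, DMSO, CH2Cl2, −78 to −40 °C; Et3N, −78 °C to rt
Reagents that add atoms: none
Why: Under Swern conditions a primary triethylsilyl ether is cleaved by the chlorosulfonium salt and oxidised in the same flask while the tertiary one is inert; the aldehyde has no α-hydrogen and cannot racemise.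

Step 4
Reactants: 5 (S)-4-benzyl-3-propionyloxazolidin-2-one; 6 2-((4-methoxybenzyl)oxy)acetaldehyde
Product: 8 (S)-4-benzyl-3-[(2S,3S)-3-hydroxy-4-((4-methoxybenzyl)oxy)-2-methylbutanoyl]oxazolidin-2-one, via dibutylboron Z-enolate 7 (not isolated)
Conditions: Bu2BOTf, i-Pr2NEt, CH2Cl2, 0 °C; 6, −78 to 0 °C; pH 7 buffer, MeOH, H2O2
Reagents that add atoms: none
Why: Evans syn aldol: the Z-boron enolate reacts through a chair (Zimmerman–Traxler) transition state on the face away from the benzyl group, which sets C4 (S) and C5 (S) syn.

Step 5
Reactants: 8 aldol adduct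
Product: 9 (2S,3S)-3-hydroxy-N-methoxy-4-((4-methoxybenzyl)oxy)-N,2-dimethylbutanamide
Conditions: MeNH(OMe)·HCl, AlMe3, CH2Cl2, −20 to 0 °C
Reagents that add atoms: N,O-dimethylhydroxylamine hydrochloride, CNOC.Cl
Why: Aluminium amide transamidation of a β-hydroxy imide (the free hydroxyl assists as its aluminium alkoxide) gives the Weinreb amide and returns the auxiliary.

Step 6
Reactants: 9 hydroxy Weinreb amide
Product: 10 (2S,3S)-3-((tert-butyldimethylsilyl)oxy)-N-methoxy-4-((4-methoxybenzyl)oxy)-N,2-dimethylbutanamide
Conditions: t-BuMe2SiOTf, 2,6-lutidine, CH2Cl2, 0 °C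
Reagents that add atoms: tert-butyldimethylsilyl trifluoromethanesulfonate, CC(C)(C)[Si](C)(C)OS(=O)(=O)C(F)(F)F
Why: Standard silylation of a secondary alcohol; a bulky non-chelating group on O5 is needed for the Felkin–Anh-controlled steps at C6.

Step 7
Reactants: 10 silylated Weinreb amide
Product: 11 (3S,4S)-4-((tert-butyldimethylsilyl)oxy)-5-((4-methoxybenzyl)oxy)-3-methylpentan-2-one
Conditions: MeMgBr, THF, 0 °C
Reagents that add atoms: methylmagnesium bromide, C[Mg]Br
Why: The magnesium chelate of the Weinreb adduct stops the Grignard addition at the ketone stage, and C4 is never exposed to free base.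

Step 8
Reactants: 11 methyl ketone; 4 (R)-2-methyl-2-(triethylsilyloxy)but-3-enal
Product: 13 (3R,7S,8S)-8-((tert-butyldimethylsilyl)oxy)-4-hydroxy-9-((4-methoxybenzyl)oxy)-3,7-dimethyl-3-(triethylsilyloxy)non-1-en-6-one (both C1 carbinol epimers), via lithium enolate 12 (not isolated)
Conditions: LiN(i-Pr)2, THF, −78 °C; 4, −78 °C; aq. NH4Cl at −78 °C
Reagents that add atoms: none
Why: Kinetic deprotonation at the methyl group and aldol addition to the non-enolisable aldehyde form C1–C2; the new carbinol centre is oxidised in step 9, so its configuration does not matter.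

Step 9
Reactants: 13 β-hydroxy ketone
Product: 14 (3R,7S,8S)-8-((tert-butyldimethylsilyl)oxy)-9-((4-methoxybenzyl)oxy)-3,7-dimethyl-3-(triethylsilyloxy)non-1-ene-4,6-dione
Conditions: Dess–Martin periodinane, NaHCO3, CH2Cl2, 0 °C to rt
Reagents that add atoms: none
Why: Dess–Martin oxidation of a β-hydroxy ketone gives the 1,3-diketone under non-basic conditions that spare C4 and the β-silyloxy group.

Step 10
Reactants: 14 silyloxy 1,3-diketone
Product: 16 (R)-5-[(2S,3S)-3-((tert-butyldimethylsilyl)oxy)-4-((4-methoxybenzyl)oxy)butan-2-yl]-2-methyl-2-vinylfuran-3(2H)-one, via hydroxy diketone 15 (not isolated)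
Conditions: 1 M aq. HCl, THF, 0 °C to rt
Reagents that add atoms: none
Why: Acid cleaves the triethylsilyl ether faster than the hindered tert-butyldimethylsilyl ether; the freed tertiary hydroxyl adds to the C3 carbonyl (5-exo-trig) and the hemiketal dehydrates, the classical cyclodehydration of α'-hydroxy 1,3-diketones to 3(2H)-furanones.

Step 11
Reactants: 16 furanone 4-methoxybenzyl ether
Product: 17 (R)-5-[(2S,3S)-3-((tert-butyldimethylsilyl)oxy)-4-hydroxybutan-2-yl]-2-methyl-2-vinylfuran-3(2H)-one
Conditions: DDQ, CH2Cl2/pH 7 buffer, 0 °C
Reagents that add atoms: none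
Why: Oxidative cleavage of the 4-methoxybenzyl ether leaves the silyl ether, the vinyl group and the electron-poor enol ether untouched.

Step 12
Reactants: 17 primary alcohol
Product: 18 (2S,3S)-2-((tert-butyldimethylsilyl)oxy)-3-[(R)-5-methyl-4-oxo-5-vinyl-4,5-dihydrofuran-2-yl]butanal
Conditions: Dess–Martin periodinane, NaHCO3, CH2Cl2, 0 °C
Reagents that add atoms: none
Why: Dess–Martin oxidation gives the α-silyloxy aldehyde without epimerising C5; it is used directly.

Step 13
Reactants: 19 tert-butyl acrylate; 20 acrolein
Product: 21 tert-butyl 3-hydroxy-2-methylenepent-4-enoate (racemic)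
Conditions: DABCO, 1,4-dioxane/H2O, rt
Reagents that add atoms: none
Why: Morita–Baylis–Hillman reaction: the amine–acrylate zwitterion adds to the aldehyde group of acrolein and the amine is expelled.

Step 14
Reactants: 21 tert-butyl 3-hydroxy-2-methylenepent-4-enoate
Product: 22 tert-butyl (Z)-2-(bromomethyl)penta-2,4-dienoate
Conditions: NBS, Me2S, CH2Cl2, 0 °C to rt
Reagents that add atoms: N-bromosuccinimide, O=C1CCC(=O)N1Br
Why: The bromosulfonium salt activates the alcohol and bromide attacks with allylic transposition (SN2') to the conjugated Z bromide, as known for Morita–Baylis–Hillman alcohols; any allylic isomer would lead to the same organoindium reagent.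

Step 15
Reactants: 18 aldehyde; 22 dienyl bromide
Product: 24 tert-butyl (3S,4R,5S,6S)-5-((tert-butyldimethylsilyl)oxy)-4-hydroxy-6-[(R)-5-methyl-4-oxo-5-vinyl-4,5-dihydrofuran-2-yl]-2-methylene-3-vinylheptanoate, via allylindium reagent 23 (not isolated)
Conditions: In powder, THF/H2O, rt
Reagents that add atoms: none
Why: Barbier allylation: the allylindium reagent bonds through its vinyl-bearing carbon in a chair transition state, the Z-configured reagent placing hydroxyl and vinyl syn, and attack anti to the C5 silyloxy group (Felkin–Anh) selects the aldehyde face. C7 is thereby set as required (S in this open-chain form) while C6 is obtained as its R epimer, which steps 16 and 17 correct; the tert-butyl ester prevents lactonisation of the C6 alkoxide.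

Step 16
Reactants: 24 homoallylic alcohol (6R)
Product: 25 tert-butyl (3S,5S,6S)-5-((tert-butyldimethylsilyl)oxy)-6-[(R)-5-methyl-4-oxo-5-vinyl-4,5-dihydrofuran-2-yl]-2-methylene-4-oxo-3-vinylheptanoate
Conditions: Dess–Martin periodinane, NaHCO3, CH2Cl2, 0 °C; filtered and used at once
Reagents that add atoms: none
Why: Buffered Dess–Martin oxidation removes the wrongly configured C6 centre without base, and any C6 epimer of 24 converges on the same ketone; 25 is not stored or chromatographed so that the doubly allylic C7–H is not enolised.

Step 17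
Reactants: 25 C6 ketone
Product: 26 tert-butyl (3S,4S,5S,6S)-5-((tert-butyldimethylsilyl)oxy)-4-hydroxy-6-[(R)-5-methyl-4-oxo-5-vinyl-4,5-dihydrofuran-2-yl]-2-methylene-3-vinylheptanoate
Conditions: NaBH4, CeCl3·7H2O, MeOH, −78 °C
Reagents that add atoms: none
Why: Luche reduction: hydride attacks anti to the C5 silyloxy group and anti to the acrylate-bearing substituent on C7 (Felkin–Anh control from both neighbours, mutually reinforcing), which gives the 6S alcohol with C5/C6 syn and the C6 oxygen anti to the C7 vinyl group.

Step 18
Reactants: 26 homoallylic alcohol (6S)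
Product: 27 tert-butyl (3S,4S,5S,6S)-5-((tert-butyldimethylsilyl)oxy)-4-(isobutyryloxy)-6-[(R)-5-methyl-4-oxo-5-vinyl-4,5-dihydrofuran-2-yl]-2-methylene-3-vinylheptanoate
Conditions: (i-PrCO)2O, DMAP, Et3N, CH2Cl2, 0 °C to rt
Reagents that add atoms: isobutyric anhydride, CC(C)C(=O)OC(=O)C(C)C
Why: DMAP-catalysed acylation of the secondary alcohol with retention of configuration.

Step 19
Reactants: 27 triene ester
Product: 28 tert-butyl 2-[(4S,5S,6S,7S,10R,8Z)-5-((tert-butyldimethylsilyl)oxy)-6-(isobutyryloxy)-4,10-dimethyl-1-oxo-3,10-epoxycyclodeca-2,8-dien-7-yl]acrylate (germacrane numbering)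
Conditions: second-generation Grubbs catalyst (H2IMes)(PCy3)Cl2Ru=CHPh, 1,4-benzoquinone, toluene (high dilution), 80 °C
Reagents that add atoms: none
Why: After loss of PCy3 the catalyst initiates at the less hindered C7 vinyl group to give a ruthenium alkylidene at C8; [2+2] cycloaddition with the C10 vinyl group gives a ruthenacyclobutane whose cycloreversion releases the C8=C9 bond and Ru=CH2, and loss of ethylene drives the cycle. The closest known reaction type is ring-closing olefin metathesis to medium-ring carbocycles with a vinyl group on a quaternary carbon as the slow partner. The ten-membered carbocycle (a nine-membered ring when counted through the furanone oxygen) is closed by joining two terminal alkenes, and because the planar furanone already holds C3 and C10 together only the C4–C7 segment has to fold. No stereocentre is formed; the Z geometry is imposed by the nine-membered path, in which an E alkene would be highly strained. Site selectivity is needed and is secured by the substrate: the 1,1-disubstituted electron-poor acrylate alkene and the trisubstituted enol ether are far slower partners, and closure between the C7 vinyl group and the acrylate would require a cyclobutene. Ring closure has to beat oligomerisation through the exposed C7 vinyl group, which high dilution and removal of ethylene favour. Benzoquinone suppresses ruthenium hydride migration of the skipped diene at C7.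

Step 20
Reactants: 28 cyclodecene tert-butyl ester
Product: 29 (4S,5S,6S,7S,8R,9S,10S)-5-((tert-butyldimethylsilyl)oxy)-9-iodo-6-(isobutyryloxy)-1-oxo-3,10-epoxygermacra-2,11(13)-dien-12,8-olide (C8–O and C9–I anti)
Conditions: I2, NaHCO3, MeCN, 0 °C, dark
Reagents that add atoms: iodine, II
Why: Iodolactonisation of a γ,δ-unsaturated tert-butyl ester: iodonium formation at C8=C9 is reversible, the ester carbonyl oxygen attacks C8 in a 5-exo mode anti to iodine and the tert-butyl group leaves as isobutene. With H7 eclipsing the Z alkene (allylic 1,3-strain) the acrylate arm reaches only the face that gives the trans-fused lactone, that is the C8 configuration of the target.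

Step 21
Reactants: 29 iodolactone
Product: 30 (4S,5S,6S,7R,8S,10R)-5-((tert-butyldimethylsilyl)oxy)-6-(isobutyryloxy)-1-oxo-3,10-epoxygermacra-2,11(13)-dien-12,8-olide
Conditions: (Me3Si)3SiH, Et3B, air, toluene, 0 °C to rt
Reagents that add atoms: none
Why: Radical chain deiodination: the silyl radical abstracts iodine much faster than it adds to the methylene lactone, and the secondary C9 radical takes hydrogen from the silane; near-stoichiometric silane and low temperature keep hydrosilylation of the acrylate unit down.

Step 22
Reactants: 30 silyl ether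
Product: 31 CNP0141385.1, (4S,5S,6S,7R,8S,10R)-5-hydroxy-6-(isobutyryloxy)-1-oxo-3,10-epoxygermacra-2,11(13)-dien-12,8-olide
Conditions: HF·pyridine, pyridine, THF, 0 °C to rt
Reagents that add atoms: none
Why: Acidic fluoride cleaves the silyl ether without the basic conditions that would move the isobutyrate from O6 to O5 or add to the methylene lactone.

## Compound list

1 | (S)-2-methylglycidol | OC[C@@]1(C)CO1 | starting material
2 | (R)-2-methylbut-3-ene-1,2-diol | OC[C@@](O)(C)C=C | intermediate
3 | (R)-2-methyl-1,2-bis(triethylsilyloxy)but-3-ene | CC[Si](CC)(CC)OC[C@@](O[Si](CC)(CC)CC)(C)C=C | intermediate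
4 | (R)-2-methyl-2-(triethylsilyloxy)but-3-enal | O=C[C@@](O[Si](CC)(CC)CC)(C)C=C | intermediate
5 | (S)-4-benzyl-3-propionyloxazolidin-2-one | CCC(=O)N1[C@@H](Cc2ccccc2)COC1=O | starting material
6 | 2-((4-methoxybenzyl)oxy)acetaldehyde | O=CCOCc1ccc(OC)cc1 | starting material
7 | dibutylboron Z-enolate of 5 (not isolated) | C/C=C(\OB(CCCC)CCCC)N1[C@@H](Cc2ccccc2)COC1=O | intermediate
8 | (S)-4-benzyl-3-[(2S,3S)-3-hydroxy-4-((4-methoxybenzyl)oxy)-2-methylbutanoyl]oxazolidin-2-one | O=C(N1[C@@H](Cc2ccccc2)COC1=O)[C@@H](C)[C@H](O)COCc1ccc(OC)cc1 | intermediate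
9 | (2S,3S)-3-hydroxy-N-methoxy-4-((4-methoxybenzyl)oxy)-N,2-dimethylbutanamide | CON(C)C(=O)[C@@H](C)[C@H](O)COCc1ccc(OC)cc1 | intermediate
10 | (2S,3S)-3-((tert-butyldimethylsilyl)oxy)-N-methoxy-4-((4-methoxybenzyl)oxy)-N,2-dimethylbutanamide | CON(C)C(=O)[C@@H](C)[C@H](O[Si](C)(C)C(C)(C)C)COCc1ccc(OC)cc1 | intermediate
11 | (3S,4S)-4-((tert-butyldimethylsilyl)oxy)-5-((4-methoxybenzyl)oxy)-3-methylpentan-2-one | CC(=O)[C@@H](C)[C@H](O[Si](C)(C)C(C)(C)C)COCc1ccc(OC)cc1 | intermediate
12 | lithium enolate of 11 at the methyl carbon (not isolated) | C=C(O[Li])[C@@H](C)[C@H](O[Si](C)(C)C(C)(C)C)COCc1ccc(OC)cc1 | intermediate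
13 | (3R,7S,8S)-8-((tert-butyldimethylsilyl)oxy)-4-hydroxy-9-((4-methoxybenzyl)oxy)-3,7-dimethyl-3-(triethylsilyloxy)non-1-en-6-one, both carbinol epimers | C=C[C@@](C)(O[Si](CC)(CC)CC)C(O)CC(=O)[C@@H](C)[C@H](O[Si](C)(C)C(C)(C)C)COCc1ccc(OC)cc1 | intermediate
14 | (3R,7S,8S)-8-((tert-butyldimethylsilyl)oxy)-9-((4-methoxybenzyl)oxy)-3,7-dimethyl-3-(triethylsilyloxy)non-1-ene-4,6-dione | C=C[C@@](C)(O[Si](CC)(CC)CC)C(=O)CC(=O)[C@@H](C)[C@H](O[Si](C)(C)C(C)(C)C)COCc1ccc(OC)cc1 | intermediate
15 | (3R,7S,8S)-8-((tert-butyldimethylsilyl)oxy)-3-hydroxy-9-((4-methoxybenzyl)oxy)-3,7-dimethylnon-1-ene-4,6-dione (not isolated) | C=C[C@@](C)(O)C(=O)CC(=O)[C@@H](C)[C@H](O[Si](C)(C)C(C)(C)C)COCc1ccc(OC)cc1 | intermediate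
16 | (R)-5-[(2S,3S)-3-((tert-butyldimethylsilyl)oxy)-4-((4-methoxybenzyl)oxy)butan-2-yl]-2-methyl-2-vinylfuran-3(2H)-one | C=C[C@@]1(C)OC(=CC1=O)[C@@H](C)[C@H](O[Si](C)(C)C(C)(C)C)COCc1ccc(OC)cc1 | intermediate
17 | (R)-5-[(2S,3S)-3-((tert-butyldimethylsilyl)oxy)-4-hydroxybutan-2-yl]-2-methyl-2-vinylfuran-3(2H)-one | C=C[C@@]1(C)OC(=CC1=O)[C@@H](C)[C@H](O[Si](C)(C)C(C)(C)C)CO | intermediate
18 | (2S,3S)-2-((tert-butyldimethylsilyl)oxy)-3-[(R)-5-methyl-4-oxo-5-vinyl-4,5-dihydrofuran-2-yl]butanal | C=C[C@@]1(C)OC(=CC1=O)[C@@H](C)[C@H](O[Si](C)(C)C(C)(C)C)C=O | intermediate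
19 | tert-butyl acrylate | C=CC(=O)OC(C)(C)C | starting material
20 | acrolein | C=CC=O | starting material
21 | tert-butyl 3-hydroxy-2-methylenepent-4-enoate (racemic) | C=CC(O)C(=C)C(=O)OC(C)(C)C | intermediate
22 | tert-butyl (Z)-2-(bromomethyl)penta-2,4-dienoate | C=C/C=C(\CBr)C(=O)OC(C)(C)C | intermediate
23 | allylindium reagent from 22, written as the dibromoindium species (not isolated) | C=C/C=C(\C[In](Br)Br)C(=O)OC(C)(C)C | intermediate
24 | tert-butyl (3S,4R,5S,6S)-5-((tert-butyldimethylsilyl)oxy)-4-hydroxy-6-[(R)-5-methyl-4-oxo-5-vinyl-4,5-dihydrofuran-2-yl]-2-methylene-3-vinylheptanoate | C=C[C@@]1(C)OC(=CC1=O)[C@@H](C)[C@H](O[Si](C)(C)C(C)(C)C)[C@H](O)[C@@H](C=C)C(=C)C(=O)OC(C)(C)C | intermediate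
25 | tert-butyl (3S,5S,6S)-5-((tert-butyldimethylsilyl)oxy)-6-[(R)-5-methyl-4-oxo-5-vinyl-4,5-dihydrofuran-2-yl]-2-methylene-4-oxo-3-vinylheptanoate | C=C[C@@]1(C)OC(=CC1=O)[C@@H](C)[C@H](O[Si](C)(C)C(C)(C)C)C(=O)[C@@H](C=C)C(=C)C(=O)OC(C)(C)C | intermediate
26 | tert-butyl (3S,4S,5S,6S)-5-((tert-butyldimethylsilyl)oxy)-4-hydroxy-6-[(R)-5-methyl-4-oxo-5-vinyl-4,5-dihydrofuran-2-yl]-2-methylene-3-vinylheptanoate | C=C[C@@]1(C)OC(=CC1=O)[C@@H](C)[C@H](O[Si](C)(C)C(C)(C)C)[C@@H](O)[C@@H](C=C)C(=C)C(=O)OC(C)(C)C | intermediate
27 | tert-butyl (3S,4S,5S,6S)-5-((tert-butyldimethylsilyl)oxy)-4-(isobutyryloxy)-6-[(R)-5-methyl-4-oxo-5-vinyl-4,5-dihydrofuran-2-yl]-2-methylene-3-vinylheptanoate | C=C[C@@]1(C)OC(=CC1=O)[C@@H](C)[C@H](O[Si](C)(C)C(C)(C)C)[C@@H](OC(=O)C(C)C)[C@@H](C=C)C(=C)C(=O)OC(C)(C)C | intermediate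
28 | tert-butyl 2-[(4S,5S,6S,7S,10R,8Z)-5-((tert-butyldimethylsilyl)oxy)-6-(isobutyryloxy)-4,10-dimethyl-1-oxo-3,10-epoxycyclodeca-2,8-dien-7-yl]acrylate | C[C@]12OC(=CC1=O)[C@@H](C)[C@H](O[Si](C)(C)C(C)(C)C)[C@@H](OC(=O)C(C)C)[C@H](C(=C)C(=O)OC(C)(C)C)/C=C\2 | intermediate
29 | (4S,5S,6S,7S,8R,9S,10S)-5-((tert-butyldimethylsilyl)oxy)-9-iodo-6-(isobutyryloxy)-1-oxo-3,10-epoxygermacra-2,11(13)-dien-12,8-olide | C=C1C(=O)O[C@H]2[C@H](I)[C@@]3(C)OC(=CC3=O)[C@@H](C)[C@H](O[Si](C)(C)C(C)(C)C)[C@@H](OC(=O)C(C)C)[C@H]12 | intermediate
30 | (4S,5S,6S,7R,8S,10R)-5-((tert-butyldimethylsilyl)oxy)-6-(isobutyryloxy)-1-oxo-3,10-epoxygermacra-2,11(13)-dien-12,8-olide | C=C1C(=O)O[C@H]2C[C@@]3(C)OC(=CC3=O)[C@@H](C)[C@H](O[Si](C)(C)C(C)(C)C)[C@@H](OC(=O)C(C)C)[C@H]12 | intermediate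
31 | CNP0141385.1, (4S,5S,6S,7R,8S,10R)-5-hydroxy-6-(isobutyryloxy)-1-oxo-3,10-epoxygermacra-2,11(13)-dien-12,8-olide | C=C1C(=O)O[C@H]2C[C@@]3(C)OC(=CC3=O)[C@@H](C)[C@H](O)[C@@H](OC(=O)C(C)C)[C@H]12 | target

## Step count and risks

Total: 22 steps. Longest linear sequence: 17 steps (steps 4–12 and 15–22, from 5 and 6).

**Step 19 (key step).** Oligomerisation through the exposed C7 vinyl group may outrun closure onto the hindered C10 vinyl group, the alkylidene may be held as a chelate by the neighbouring ester carbonyls, and the skipped diene at C7 may migrate into conjugation. The fallback closes the ring one stage earlier, on the free alcohol. Alcohol 26, which lacks the C6 ester and is less crowded, is submitted to the same metathesis to give the hydroxy cyclodecene F1. Acylation of F1 with isobutyric anhydride and DMAP returns to the route at 28.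

**Step 16 (with step 17).** Enolisation of the β,γ-unsaturated ketone may scramble C7 or move a double bond into conjugation, and the hydride may not discriminate the two faces well enough. The fallback inverts C6 by substitution instead of by redox. Alcohol 24 is esterified under Mitsunobu conditions (PPh3, diisopropyl azodicarboxylate, 4-nitrobenzoic acid) to the inverted 4-nitrobenzoate F3. Mild methanolysis (K2CO3, MeOH) releases alcohol 26, where the route is rejoined.

**Step 15.** Facial or simple diastereoselection may be poor because the pentadienylindium species equilibrates, or bonding may occur at the terminal carbon. The fallback uses a configurationally fixed reagent. Bromide 22 is converted with bis(pinacolato)diboron, CuCl and KOt-Bu into the allylboronate F2. F2 adds to aldehyde 18 through a closed six-membered transition state (thermal or with Sc(OTf)3) and gives 24 after work-up.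

**Step 20.** The iodonium ion may be captured by the C6 ester carbonyl or the silyl ether oxygen instead of the weakly nucleophilic tert-butyl ester, or adventitious acid may remove the silyl group. The fallback separates ester cleavage from ring closure. Ester 28 is cleaved with Me3SiOTf and 2,6-lutidine to the carboxylic acid F4. Its carboxylate is then cyclised under kinetic conditions (I2, KI, NaHCO3, aqueous MeCN) to 29.

**Step 21.** The silyl radical may add to the methylene lactone, or the C9 radical may add to the acrylate unit of a second molecule. The fallback masks the acceptor. Iodolactone 29 takes up dimethylamine at C13 to give the amino iodolactone F5. Radical deiodination then gives the amino lactone F6. Quaternisation with MeI gives the ammonium iodide F7, and NaHCO3 eliminates trimethylamine to restore the methylene group, returning at 30.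

## Further compounds

F1 | step 19 | tert-butyl 2-[(4S,5S,6S,7S,10R,8Z)-5-((tert-butyldimethylsilyl)oxy)-6-hydroxy-4,10-dimethyl-1-oxo-3,10-epoxycyclodeca-2,8-dien-7-yl]acrylate | C[C@]12OC(=CC1=O)[C@@H](C)[C@H](O[Si](C)(C)C(C)(C)C)[C@@H](O)[C@H](C(=C)C(=O)OC(C)(C)C)/C=C\2
F2 | step 15 | tert-butyl (E)-2-[(4,4,5,5-tetramethyl-1,3,2-dioxaborolan-2-yl)methyl]penta-2,4-dienoate | C=C/C=C(\CB1OC(C)(C)C(C)(C)O1)C(=O)OC(C)(C)C
F3 | step 16 | 4-nitrobenzoate of 26 (C6 inverted relative to 24) | C=C[C@@]1(C)OC(=CC1=O)[C@@H](C)[C@H](O[Si](C)(C)C(C)(C)C)[C@@H](OC(=O)c2ccc(cc2)[N+](=O)[O-])[C@@H](C=C)C(=C)C(=O)OC(C)(C)C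
F4 | step 20 | 2-[(4S,5S,6S,7S,10R,8Z)-5-((tert-butyldimethylsilyl)oxy)-6-(isobutyryloxy)-4,10-dimethyl-1-oxo-3,10-epoxycyclodeca-2,8-dien-7-yl]acrylic acid | C[C@]12OC(=CC1=O)[C@@H](C)[C@H](O[Si](C)(C)C(C)(C)C)[C@@H](OC(=O)C(C)C)[C@H](C(=C)C(=O)O)/C=C\2
F5 | step 21 | dimethylamine adduct of 29 at C13 (C11 epimers) | CN(C)CC1C(=O)O[C@H]2[C@H](I)[C@@]3(C)OC(=CC3=O)[C@@H](C)[C@H](O[Si](C)(C)C(C)(C)C)[C@@H](OC(=O)C(C)C)[C@H]12
F6 | step 21 | dimethylamine adduct of 30 at C13 (C11 epimers) | CN(C)CC1C(=O)O[C@H]2C[C@@]3(C)OC(=CC3=O)[C@@H](C)[C@H](O[Si](C)(C)C(C)(C)C)[C@@H](OC(=O)C(C)C)[C@H]12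
F7 | step 21 | trimethylammonium iodide derived from F6 | C[N+](C)(C)CC1C(=O)O[C@H]2C[C@@]3(C)OC(=CC3=O)[C@@H](C)[C@H](O[Si](C)(C)C(C)(C)C)[C@@H](OC(=O)C(C)C)[C@H]12.[I-]
A1 | alternative 1 | cyclodeca-2,5-dienone from the alkynyl anionic oxy-Cope ring expansion | O=C1/C=C\[C@@H](C)/C=C/[C@H](C(=C)COCc2ccc(OC)cc2)[C@@H](O[Si](C)(C)C(C)(C)C)C[C@@]1(C)O[Si](CC)(CC)CC
A2 | alternative 2 | oxygen-bridged (Z)-cyclodecenone from the oxonium ylide ring expansion | C[C@@H]1[C@H]2CC(=O)[C@](C)(O2)C/C=C\[C@H](O[Si](CC)(CC)CC)[C@H]1O[Si](C)(C)C(C)(C)C
A3 | alternative 3 | isoxazoline-bridged carbocycle from the nitrile oxide cycloaddition | O=C1C[C@@H]2[C@@H](O1)C[C@@](C)(O[Si](CC)(CC)CC)C3=NO[C@H](C3)[C@@H](C)[C@H](O[Si](C)(C)C(C)(C)C)[C@H]2OC(=O)C(C)C
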